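**Plan**

- Retrosynthesis: ring C is opened at O1–C2 (cyclodehydration) and C2–C3 (Baker–Venkataraman aroyl shift from O1), which releases ring B as a 2,4-bis(silyloxy)benzoyl unit. C4–C4a is then cut (ortho-lithiation/acylation with a 5-methylhex-4-enoyl amide).
- Ring A is cut at C8–C8a, C6–C7 and C4a–C8a into 3-methoxy-2-prenylcyclobutenone and an (R)-configured siloxyalkyne that already carries the C8 side chain.
- Enabling feature: ring A is a fully substituted phloroglucinol (O1 on C8a, oxygens on C5 and C7, prenyl on C6, hydroxyalkenyl chain on C8). In the benzannulation its three oxygens come from three different sources: the ketene carbonyl (free OH, future O1), the cyclobutenone methoxy (future 5-OH) and the alkyne siloxy group (future 7-OH). They are therefore differentiated from the start and C6/C8 cannot be interchanged.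
- Forward order: ring A by benzannulation, acylation of its single C–H (C4a), then ring C closed onto preformed ring B. The 5-oxygen is carried as a methyl ether because its cleavage through the magnesium chelate with C4=O is fast and precedented with prenyl groups present; all silyl groups leave in one final fluoride step.
- Stereochemistry: the only stereocentre (R, carbinol of the C8 chain) comes from a Sharpless kinetic resolution of racemic 2-methylhex-1-en-5-yn-3-ol and travels as a TBS ether, away from every reacting site.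

Key step: step 7

Abbreviations: TBS = tert-butyldimethylsilyl, TIPS = triisopropylsilyl, TMS = trimethylsilyl, MOM = methoxymethyl.
Assumption: ketene is drawn from a standard acetone-pyrolysis generator, so acetone is counted as the starting material of step 2.

**Route**

Step 1
Reactants: 1 2-chloro-1,1-dimethoxyethane; 2 1-bromo-3-methylbut-2-ene (prenyl bromide)
Product: 4 1-methoxy-5-methylhex-4-en-1-yne, via sodium methoxyacetylide 3 (not isolated)
Conditions: NaNH2 (3.0 equiv), liq. NH3, −33 °C; then 2, Et2O, −33 °C; NH4Cl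
Reagents that add atoms: none
Why: Threefold action of NaNH2 on the chloroacetal (loss of methanol, loss of HCl, deprotonation) should give the alkali alkoxyacetylide, which is alkylated by SN2 on the allylic bromide (classical alkoxyalkyne synthesis in liquid ammonia).

Step 2
Reactants: 4 1-methoxy-5-methylhex-4-en-1-yne; 5 acetone
Product: 7 3-methoxy-2-(3-methylbut-2-en-1-yl)cyclobut-2-en-1-one, via ketene 6 (not isolated)
Conditions: ketene gas (pyrolysis of 5, ca. 700 °C, ketene generator) passed into 4, CH2Cl2, 0 °C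
Reagents that add atoms: none
Why: Thermal [2+2] cycloaddition of ketene with the electron-rich ynol ether, in which the nucleophilic alkyne carbon (the one bearing the prenyl group) attacks the ketene carbonyl carbon, so the 2-alkyl-3-alkoxycyclobutenone should form.

Step 3
Reactants: 8 methacrolein; 9 propargyl bromide
Product: 10 rac-2-methylhex-1-en-5-yn-3-ol
Conditions: Zn dust, THF–sat. aq. NH4Cl, 0 °C to rt
Reagents that add atoms: none
Why: Zinc-mediated Barbier propargylation, in which the allenylzinc species adds 1,2 to the enal through an SE2' transition state and should give the racemic homopropargylic alcohol.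

Step 4
Reactants: 10 rac-2-methylhex-1-en-5-yn-3-ol
Product: 11 (3R)-2-methylhex-1-en-5-yn-3-ol
Conditions: Ti(OiPr)4 (0.15 equiv), L-(+)-diisopropyl tartrate (0.18 equiv), t-BuOOH (0.6 equiv), 4 Å MS, CH2Cl2, −20 °C; unreacted alcohol recovered
Reagents that add atoms: none
Why: Sharpless kinetic resolution, in which the L-(+)-tartrate catalyst epoxidises the (S)-allylic alcohol much faster (erythro-selective oxygen delivery), so that the unreacted (R)-enantiomer should be recovered enantiomerically enriched past half conversion; this sets the only stereocentre.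

Step 5
Reactants: 11 (3R)-2-methylhex-1-en-5-yn-3-ol
Product: 12 (3R)-3-(TBS-oxy)-2-methylhex-1-en-5-yne
Conditions: TBSCl, imidazole, DMF, rt
Reagents that add atoms: tert-butyldimethylsilyl chloride, CC(C)(C)[Si](C)(C)Cl
Why: Standard silylation of a secondary alcohol, which masks the hydroxyl against acylation by the ketenes of step 7.

Step 6
Reactants: 12 (3R)-3-(TBS-oxy)-2-methylhex-1-en-5-yne
Product: 15 (3R)-3-(TBS-oxy)-2-methyl-6-(TIPS-oxy)hex-1-en-5-yne, via lithium acetylide 13 (not isolated), via lithium ynolate 14 (not isolated)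
Conditions: n-BuLi, THF, −78 °C; t-BuOOLi (from t-BuOOH and LiHMDS), −78 to 0 °C; TIPSOTf, −78 °C
Reagents that add atoms: tert-butyl hydroperoxide, CC(C)(C)OO; triisopropylsilyl triflate, CC(C)[Si](C(C)C)(C(C)C)OS(=O)(=O)C(F)(F)F
Why: Oxygen transfer from lithium tert-butyl peroxide to the lithium acetylide should give the lithium ynolate, which the bulky silyl triflate traps on oxygen to give the siloxyalkyne (known acetylide oxidation/O-silylation), with the stereocentre not involved.

Step 7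
Reactants: 7 3-methoxy-2-(3-methylbut-2-en-1-yl)cyclobut-2-en-1-one; 15 (3R)-3-(TBS-oxy)-2-methyl-6-(TIPS-oxy)hex-1-en-5-yne
Product: 19 2-[(2R)-2-(TBS-oxy)-3-methylbut-3-en-1-yl]-5-methoxy-4-(3-methylbut-2-en-1-yl)-3-(TIPS-oxy)phenol, via vinylketene 16 (not isolated), via vinylcyclobutenone 17 (not isolated), via dienylketene 18 (not isolated)
Conditions: 7 (1.0 equiv), 15 (1.2 equiv), toluene, 80 to 110 °C, sealed tube
Reagents that add atoms: none
Why: Heating opens cyclobutenone 7 by a four-electron electrocyclic ring opening to vinylketene 16, which adds [2+2] to siloxyalkyne 15 to give 4-vinylcyclobutenone 17; a second four-electron opening gives dienylketene 18, which closes ring A by a thermal disrotatory six-electron electrocyclisation (C4a–C8a) and tautomerises to phenol 19. The closest known reaction type is the Danheiser benzannulation of cyclobutenones with siloxyalkynes to resorcinol monosilyl ethers. Ring A is therefore closed by a pericyclic 6π closure under neutral conditions, not by an ionic cyclisation. No stereocentre is formed; the existing (R)-centre lies two atoms from the new ring, has no acidic hydrogen and should pass unchanged. The selectivity needed is the regiochemistry of the ketene–alkyne [2+2]: the alkyne carbon remote from oxygen is the nucleophilic one and bonds to the ketene carbonyl carbon, which puts the chain ortho (C8) and the TIPS-oxy group meta (C7) to the new hydroxyl, while the cyclobutenone fixes prenyl at C6 and methoxy at C5. The TBS ether keeps the side-chain oxygen from being acylated, and the slight excess of alkyne should limit acylation of the product phenol by 16.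

Step 8
Reactants: 19 2-[(2R)-2-(TBS-oxy)-3-methylbut-3-en-1-yl]-5-methoxy-4-(3-methylbut-2-en-1-yl)-3-(TIPS-oxy)phenol
Product: 20 2-[(2R)-2-(TBS-oxy)-3-methylbut-3-en-1-yl]-5-methoxy-1-(methoxymethoxy)-4-(3-methylbut-2-en-1-yl)-3-(TIPS-oxy)benzene
Conditions: MOMCl, iPr2NEt, CH2Cl2, 0 °C to rt
Reagents that add atoms: chloromethyl methyl ether, COCCl
Why: O-Alkylation of the phenol installs a strong ortho-directing group under amine-base conditions that leave aryl TIPS and alkyl TBS ethers intact.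

Step 9
Reactants: 21 N-methoxy-N-methylacetamide; 2 1-bromo-3-methylbut-2-ene (prenyl bromide)
Product: 23 N-methoxy-N,5-dimethylhex-4-enamide, via lithium amide enolate 22 (not isolated)
Conditions: LDA, THF, −78 °C; then 2, −78 to −30 °C
Reagents that add atoms: none
Why: Alkylation of the lithium enolate of the N-methoxy-N-methylamide with the reactive allylic bromide (enolate SN2 at low temperature) should give the 5-methylhex-4-enoyl amide.

Step 10
Reactants: 20 2-[(2R)-2-(TBS-oxy)-3-methylbut-3-en-1-yl]-5-methoxy-1-(methoxymethoxy)-4-(3-methylbut-2-en-1-yl)-3-(TIPS-oxy)benzene; 23 N-methoxy-N,5-dimethylhex-4-enamide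
Product: 25 1-{3-[(2R)-2-(TBS-oxy)-3-methylbut-3-en-1-yl]-6-methoxy-2-(methoxymethoxy)-5-(3-methylbut-2-en-1-yl)-4-(TIPS-oxy)phenyl}-5-methylhex-4-en-1-one, via aryllithium 24 (not isolated)
Conditions: n-BuLi, THF, 0 °C; then 23, −78 to 0 °C; aq. NH4Cl
Reagents that add atoms: none
Why: Directed ortho-metalation, in which the only ring hydrogen lies between OMOM and OMe so that coordination-assisted deprotonation there should outrun benzylic or allylic lithiation, followed by single acylation of the aryllithium by the N-methoxy-N-methylamide through its stable chelated tetrahedral adduct.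

Step 11
Reactants: 25 1-{3-[(2R)-2-(TBS-oxy)-3-methylbut-3-en-1-yl]-6-methoxy-2-(methoxymethoxy)-5-(3-methylbut-2-en-1-yl)-4-(TIPS-oxy)phenyl}-5-methylhex-4-en-1-one
Product: 27 1-{3-[(2R)-2-(TBS-oxy)-3-methylbut-3-en-1-yl]-2-hydroxy-6-methoxy-5-(3-methylbut-2-en-1-yl)-4-(TIPS-oxy)phenyl}-5-methylhex-4-en-1-one, via aryl trimethylsilyl ether 26 (not isolated)
Conditions: TMSOTf, 2,2'-bipyridyl, CH2Cl2, 0 °C to rt; then H2O
Reagents that add atoms: none
Why: The silyl triflate/2,2'-bipyridyl pair converts aromatic MOM ethers into aryl silyl ethers under non-protic conditions that spare TBS and TIPS ethers and prenyl groups, and water then frees the phenol, which is hydrogen-bonded to the ketone.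

Step 12
Reactants: 28 2,4-dihydroxybenzoic acid
Product: 30 2,4-bis(TIPS-oxy)benzoic acid, via silyl ester 29 (not isolated)
Conditions: TIPSOTf (3.3 equiv), Et3N, CH2Cl2, 0 °C to rt; then K2CO3, THF–MeOH–H2O, 0 °C; citric acid work-up
Reagents that add atoms: triisopropylsilyl triflate, CC(C)[Si](C(C)C)(C(C)C)OS(=O)(=O)C(F)(F)F
Why: Exhaustive silylation followed by selective hydrolysis of the silyl ester, which cleaves far faster than the aryl TIPS ethers, should give the bis-silylated acid.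

Step 13
Reactants: 30 2,4-bis(TIPS-oxy)benzoic acid; 27 1-{3-[(2R)-2-(TBS-oxy)-3-methylbut-3-en-1-yl]-2-hydroxy-6-methoxy-5-(3-methylbut-2-en-1-yl)-4-(TIPS-oxy)phenyl}-5-methylhex-4-en-1-one
Product: 32 2-[(2R)-2-(TBS-oxy)-3-methylbut-3-en-1-yl]-5-methoxy-6-(5-methylhex-4-enoyl)-4-(3-methylbut-2-en-1-yl)-3-(TIPS-oxy)phenyl 2,4-bis(TIPS-oxy)benzoate, via acid chloride 31 (not isolated)
Conditions: 30, 1-chloro-N,N,2-trimethylprop-1-en-1-amine, CH2Cl2, 0 °C to rt; then 27, Et3N, DMAP, CH2Cl2, rt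
Reagents that add atoms: none
Why: The α-chloroenamine converts the acid to its chloride without releasing HCl, so the silyl ethers survive, and DMAP-catalysed O-acylation of the single free phenol gives the aryl ester.

Step 14
Reactants: 32 2-[(2R)-2-(TBS-oxy)-3-methylbut-3-en-1-yl]-5-methoxy-6-(5-methylhex-4-enoyl)-4-(3-methylbut-2-en-1-yl)-3-(TIPS-oxy)phenyl 2,4-bis(TIPS-oxy)benzoate
Product: 34 2-[2,4-bis(TIPS-oxy)phenyl]-8-[(2R)-2-(TBS-oxy)-3-methylbut-3-en-1-yl]-5-methoxy-3,6-bis(3-methylbut-2-en-1-yl)-7-(TIPS-oxy)-4H-chromen-4-one, via 1,3-diketone 33 (not isolated)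
Conditions: LiHMDS, THF, −78 to 0 °C; AcOH quench; then AcOH, 80 °C
Reagents that add atoms: none
Why: Baker–Venkataraman rearrangement, in which the ketone enolate attacks the neighbouring aryl ester intramolecularly to give the 1,3-diketone, whose only free phenol (the future O1) adds to the aroyl carbonyl and loses water in warm acetic acid to close ring C.

Step 15
Reactants: 34 2-[2,4-bis(TIPS-oxy)phenyl]-8-[(2R)-2-(TBS-oxy)-3-methylbut-3-en-1-yl]-5-methoxy-3,6-bis(3-methylbut-2-en-1-yl)-7-(TIPS-oxy)-4H-chromen-4-one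
Product: 35 2-[2,4-bis(TIPS-oxy)phenyl]-8-[(2R)-2-(TBS-oxy)-3-methylbut-3-en-1-yl]-5-hydroxy-3,6-bis(3-methylbut-2-en-1-yl)-7-(TIPS-oxy)-4H-chromen-4-one
Conditions: MgI2·OEt2, THF, 60 °C; aq. NH4Cl/Na2S2O3 work-up
Reagents that add atoms: none
Why: MgI2 chelates between C4=O and the peri 5-methoxy oxygen and iodide removes the methyl group by SN2 (chelation-assisted demethylation known for 5-methoxy prenylflavonoids), leaving silyl ethers and prenyl groups untouched.

Step 16
Reactants: 35 2-[2,4-bis(TIPS-oxy)phenyl]-8-[(2R)-2-(TBS-oxy)-3-methylbut-3-en-1-yl]-5-hydroxy-3,6-bis(3-methylbut-2-en-1-yl)-7-(TIPS-oxy)-4H-chromen-4-one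
Product: 36 2-(2,4-dihydroxyphenyl)-5,7-dihydroxy-8-[(2R)-2-hydroxy-3-methylbut-3-en-1-yl]-3,6-bis(3-methylbut-2-en-1-yl)-4H-chromen-4-one
Conditions: TBAF, AcOH, THF, 0 °C to rt
Reagents that add atoms: none
Why: Fluoride cleaves the three aryl TIPS ethers and the secondary TBS ether in one operation, with acetic acid buffering the phenoxides of the air- and base-sensitive polyphenol.

**Compound list**

1 | 2-chloro-1,1-dimethoxyethane (chloroacetaldehyde dimethyl acetal) | COC(CCl)OC | starting material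
2 | 1-bromo-3-methylbut-2-ene (prenyl bromide) | CC(C)=CCBr | starting material
3 | sodium methoxyacetylide | COC#C[Na] | intermediate
4 | 1-methoxy-5-methylhex-4-en-1-yne | COC#CCC=C(C)C | intermediate
5 | acetone | CC(C)=O | starting material
6 | ketene | C=C=O | intermediate
7 | 3-methoxy-2-(3-methylbut-2-en-1-yl)cyclobut-2-en-1-one | COC1=C(CC=C(C)C)C(=O)C1 | intermediate
8 | methacrolein | CC(=C)C=O | starting material
9 | propargyl bromide | C#CCBr | starting material
10 | rac-2-methylhex-1-en-5-yn-3-ol | C=C(C)C(O)CC#C | intermediate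
11 | (3R)-2-methylhex-1-en-5-yn-3-ol | C=C(C)[C@H](O)CC#C | intermediate
12 | (3R)-3-(TBS-oxy)-2-methylhex-1-en-5-yne | C=C(C)[C@H](O[Si](C)(C)C(C)(C)C)CC#C | intermediate
13 | lithium acetylide of 12 | C=C(C)[C@H](O[Si](C)(C)C(C)(C)C)CC#C[Li] | intermediate
14 | lithium ynolate, lithium (4R)-4-(TBS-oxy)-5-methylhex-5-en-1-yn-1-olate | C=C(C)[C@H](O[Si](C)(C)C(C)(C)C)CC#CO[Li] | intermediate
15 | (3R)-3-(TBS-oxy)-2-methyl-6-(TIPS-oxy)hex-1-en-5-yne | C=C(C)[C@H](O[Si](C)(C)C(C)(C)C)CC#CO[Si](C(C)C)(C(C)C)C(C)C | intermediate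
16 | vinylketene, 2-(1-methoxyethenyl)-5-methylhexa-1,4-dien-1-one | C=C(OC)C(CC=C(C)C)=C=O | intermediate
17 | 4-(1-methoxyethenyl)-4-(3-methylbut-2-en-1-yl)-2-[(2R)-2-(TBS-oxy)-3-methylbut-3-en-1-yl]-3-(TIPS-oxy)cyclobut-2-en-1-one (both configurations at C4) | C=C(C)[C@H](O[Si](C)(C)C(C)(C)C)CC1=C(O[Si](C(C)C)(C(C)C)C(C)C)C(CC=C(C)C)(C(OC)=C)C1=O | intermediate
18 | dienylketene, 2-[(2R)-2-(TBS-oxy)-3-methylbut-3-en-1-yl]-5-methoxy-4-(3-methylbut-2-en-1-yl)-3-(TIPS-oxy)hexa-1,3,5-trien-1-one | C=C(C)[C@H](O[Si](C)(C)C(C)(C)C)CC(=C=O)C(O[Si](C(C)C)(C(C)C)C(C)C)=C(CC=C(C)C)C(OC)=C | intermediate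
19 | 2-[(2R)-2-(TBS-oxy)-3-methylbut-3-en-1-yl]-5-methoxy-4-(3-methylbut-2-en-1-yl)-3-(TIPS-oxy)phenol | C=C(C)[C@H](O[Si](C)(C)C(C)(C)C)Cc1c(O[Si](C(C)C)(C(C)C)C(C)C)c(CC=C(C)C)c(OC)cc1O | intermediate
20 | MOM ether of 19 | C=C(C)[C@H](O[Si](C)(C)C(C)(C)C)Cc1c(O[Si](C(C)C)(C(C)C)C(C)C)c(CC=C(C)C)c(OC)cc1OCOC | intermediate
21 | N-methoxy-N-methylacetamide | CC(=O)N(C)OC | starting material
22 | lithium enolate of 21 | C=C(O[Li])N(C)OC | intermediate
23 | N-methoxy-N,5-dimethylhex-4-enamide | CC(C)=CCCC(=O)N(C)OC | intermediate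
24 | aryllithium from 20 (lithium at the carbon between OMOM and OMe) | C=C(C)[C@H](O[Si](C)(C)C(C)(C)C)Cc1c(O[Si](C(C)C)(C(C)C)C(C)C)c(CC=C(C)C)c(OC)c([Li])c1OCOC | intermediate
25 | 1-{3-[(2R)-2-(TBS-oxy)-3-methylbut-3-en-1-yl]-6-methoxy-2-(methoxymethoxy)-5-(3-methylbut-2-en-1-yl)-4-(TIPS-oxy)phenyl}-5-methylhex-4-en-1-one | C=C(C)[C@H](O[Si](C)(C)C(C)(C)C)Cc1c(O[Si](C(C)C)(C(C)C)C(C)C)c(CC=C(C)C)c(OC)c(C(=O)CCC=C(C)C)c1OCOC | intermediate
26 | aryl trimethylsilyl ether of 27 | C=C(C)[C@H](O[Si](C)(C)C(C)(C)C)Cc1c(O[Si](C(C)C)(C(C)C)C(C)C)c(CC=C(C)C)c(OC)c(C(=O)CCC=C(C)C)c1O[Si](C)(C)C | intermediate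
27 | 1-{3-[(2R)-2-(TBS-oxy)-3-methylbut-3-en-1-yl]-2-hydroxy-6-methoxy-5-(3-methylbut-2-en-1-yl)-4-(TIPS-oxy)phenyl}-5-methylhex-4-en-1-one | C=C(C)[C@H](O[Si](C)(C)C(C)(C)C)Cc1c(O[Si](C(C)C)(C(C)C)C(C)C)c(CC=C(C)C)c(OC)c(C(=O)CCC=C(C)C)c1O | intermediate
28 | 2,4-dihydroxybenzoic acid | O=C(O)c1ccc(O)cc1O | starting material
29 | triisopropylsilyl 2,4-bis(TIPS-oxy)benzoate | CC(C)[Si](OC(=O)c1ccc(O[Si](C(C)C)(C(C)C)C(C)C)cc1O[Si](C(C)C)(C(C)C)C(C)C)(C(C)C)C(C)C | intermediate
30 | 2,4-bis(TIPS-oxy)benzoic acid | O=C(O)c1ccc(O[Si](C(C)C)(C(C)C)C(C)C)cc1O[Si](C(C)C)(C(C)C)C(C)C | intermediate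
31 | 2,4-bis(TIPS-oxy)benzoyl chloride | O=C(Cl)c1ccc(O[Si](C(C)C)(C(C)C)C(C)C)cc1O[Si](C(C)C)(C(C)C)C(C)C | intermediate
32 | 2-[(2R)-2-(TBS-oxy)-3-methylbut-3-en-1-yl]-5-methoxy-6-(5-methylhex-4-enoyl)-4-(3-methylbut-2-en-1-yl)-3-(TIPS-oxy)phenyl 2,4-bis(TIPS-oxy)benzoate | C=C(C)[C@H](O[Si](C)(C)C(C)(C)C)Cc1c(O[Si](C(C)C)(C(C)C)C(C)C)c(CC=C(C)C)c(OC)c(C(=O)CCC=C(C)C)c1OC(=O)c2ccc(O[Si](C(C)C)(C(C)C)C(C)C)cc2O[Si](C(C)C)(C(C)C)C(C)C | intermediate
33 | 1-{3-[(2R)-2-(TBS-oxy)-3-methylbut-3-en-1-yl]-2-hydroxy-6-methoxy-5-(3-methylbut-2-en-1-yl)-4-(TIPS-oxy)phenyl}-3-[2,4-bis(TIPS-oxy)phenyl]-2-(3-methylbut-2-en-1-yl)propane-1,3-dione (C2 unassigned, enolisable) | C=C(C)[C@H](O[Si](C)(C)C(C)(C)C)Cc1c(O[Si](C(C)C)(C(C)C)C(C)C)c(CC=C(C)C)c(OC)c(C(=O)C(CC=C(C)C)C(=O)c2ccc(O[Si](C(C)C)(C(C)C)C(C)C)cc2O[Si](C(C)C)(C(C)C)C(C)C)c1O | intermediate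
34 | 2-[2,4-bis(TIPS-oxy)phenyl]-8-[(2R)-2-(TBS-oxy)-3-methylbut-3-en-1-yl]-5-methoxy-3,6-bis(3-methylbut-2-en-1-yl)-7-(TIPS-oxy)-4H-chromen-4-one | C=C(C)[C@H](O[Si](C)(C)C(C)(C)C)Cc1c(O[Si](C(C)C)(C(C)C)C(C)C)c(CC=C(C)C)c(OC)c2c(=O)c(CC=C(C)C)c(-c3ccc(O[Si](C(C)C)(C(C)C)C(C)C)cc3O[Si](C(C)C)(C(C)C)C(C)C)oc12 | intermediate
35 | 2-[2,4-bis(TIPS-oxy)phenyl]-8-[(2R)-2-(TBS-oxy)-3-methylbut-3-en-1-yl]-5-hydroxy-3,6-bis(3-methylbut-2-en-1-yl)-7-(TIPS-oxy)-4H-chromen-4-one | C=C(C)[C@H](O[Si](C)(C)C(C)(C)C)Cc1c(O[Si](C(C)C)(C(C)C)C(C)C)c(CC=C(C)C)c(O)c2c(=O)c(CC=C(C)C)c(-c3ccc(O[Si](C(C)C)(C(C)C)C(C)C)cc3O[Si](C(C)C)(C(C)C)C(C)C)oc12 | intermediate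
36 | 2-(2,4-dihydroxyphenyl)-5,7-dihydroxy-8-[(2R)-2-hydroxy-3-methylbut-3-en-1-yl]-3,6-bis(3-methylbut-2-en-1-yl)-4H-chromen-4-one | C=C(C)[C@H](O)Cc1c(O)c(CC=C(C)C)c(O)c2c(=O)c(CC=C(C)C)c(-c3ccc(O)cc3O)oc12 | target

**Step count**

Total: 16 steps. Longest linear sequence: 12 steps, from methacrolein 8 to 36 (steps 3, 4, 5, 6, 7, 8, 10, 11, 13, 14, 15, 16).

**Steps most likely to fail**

Step 7 (benzannulation). The vinylogous-ester cyclobutenone may open too slowly, so that at the temperature required ketene dimerisation, acylation of the freshly formed phenol by the vinylketene, or stalling at the vinylcyclobutenone stage erodes the cascade. The fallback sets out from amide 23 and alkyne 15 and comes back at phenol 19; it makes the same vinylketene 16 at room temperature by a photochemical Wolff rearrangement. Amide 23 is treated with 1-methoxyvinyllithium F1 (from methyl vinyl ether and t-BuLi, THF, −78 °C) to give 2-methoxy-7-methylocta-1,6-dien-3-one F2. Trifluoroacetylation (LiHMDS, CF3CO2CH2CF3) gives 1,1,1-trifluoro-5-methoxy-3-(3-methylbut-2-en-1-yl)hex-5-ene-2,4-dione F3, which is not isolated, and deacylative diazo transfer (MsN3, Et3N, MeCN) gives 4-diazo-2-methoxy-7-methylocta-1,6-dien-3-one F4. Irradiation of F4 with 15 (CH2Cl2, rt, then brief warming in toluene) expels nitrogen with migration of the methoxyvinyl group and should pass through 16, 17 and 18 to 19.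

Step 14 (aroyl shift and ring C closure). The intramolecular O-to-C acyl transfer may be slow on the doubly ortho-hindered ester, so that ester cleavage or silyl migration competes before the diketone is reached. The fallback sets out from MOM ketone 25 and acid chloride 31 and comes back at diketone 33; it forms the C2–C3 bond intermolecularly before the phenol is released. The lithium enolate of 25 (LiHMDS, toluene, 0 °C) is C-acylated with 31 in a crossed Claisen condensation to give the MOM-protected 1,3-diketone F5. Treatment with TMSOTf/2,2'-bipyridyl gives the aryl trimethylsilyl ether F6, which is not isolated, and water releases 33, which is cyclodehydrated in warm AcOH to 34 as in the route.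

Step 10 (ortho-lithiation and acylation). Deprotonation at the benzylic/allylic methylene groups or at the allylic carbon bearing the TBS-oxy group, or proton transfer from the amide to the hindered aryllithium, may compete with ring lithiation and acylation. The fallback sets out from phenol 19 and comes back at hydroxy ketone 27, bypassing steps 8, 10 and 11 and working on the free phenol without organolithium reagents. Magnesium-mediated ortho-formylation (MgCl2, Et3N, paraformaldehyde, MeCN, reflux) gives 3-[(2R)-2-(TBS-oxy)-3-methylbut-3-en-1-yl]-2-hydroxy-6-methoxy-5-(3-methylbut-2-en-1-yl)-4-(TIPS-oxy)benzaldehyde F7. Addition of (4-methylpent-3-en-1-yl)magnesium bromide F8 (from 5-bromo-2-methylpent-2-ene and Mg, THF) gives the benzylic alcohol F9 as a diastereomer mixture, and MnO2 (CH2Cl2, rt) oxidises it to 27.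

Further compounds
F1 | step 7 | 1-methoxyvinyllithium | C=C([Li])OC
F2 | step 7 | 2-methoxy-7-methylocta-1,6-dien-3-one | C=C(OC)C(=O)CCC=C(C)C
F3 | step 7 | 1,1,1-trifluoro-5-methoxy-3-(3-methylbut-2-en-1-yl)hex-5-ene-2,4-dione | C=C(OC)C(=O)C(CC=C(C)C)C(=O)C(F)(F)F
F4 | step 7 | 4-diazo-2-methoxy-7-methylocta-1,6-dien-3-one | C=C(OC)C(=O)C(=[N+]=[N-])CC=C(C)C
F5 | step 14 | MOM ether of diketone 33 | C=C(C)[C@H](O[Si](C)(C)C(C)(C)C)Cc1c(O[Si](C(C)C)(C(C)C)C(C)C)c(CC=C(C)C)c(OC)c(C(=O)C(CC=C(C)C)C(=O)c2ccc(O[Si](C(C)C)(C(C)C)C(C)C)cc2O[Si](C(C)C)(C(C)C)C(C)C)c1OCOC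
F6 | step 14 | aryl trimethylsilyl ether of diketone 33 | C=C(C)[C@H](O[Si](C)(C)C(C)(C)C)Cc1c(O[Si](C(C)C)(C(C)C)C(C)C)c(CC=C(C)C)c(OC)c(C(=O)C(CC=C(C)C)C(=O)c2ccc(O[Si](C(C)C)(C(C)C)C(C)C)cc2O[Si](C(C)C)(C(C)C)C(C)C)c1O[Si](C)(C)C
F7 | step 10 | 3-[(2R)-2-(TBS-oxy)-3-methylbut-3-en-1-yl]-2-hydroxy-6-methoxy-5-(3-methylbut-2-en-1-yl)-4-(TIPS-oxy)benzaldehyde | C=C(C)[C@H](O[Si](C)(C)C(C)(C)C)Cc1c(O[Si](C(C)C)(C(C)C)C(C)C)c(CC=C(C)C)c(OC)c(C=O)c1O
F8 | step 10 | (4-methylpent-3-en-1-yl)magnesium bromide | CC(C)=CCC[Mg]Br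
F9 | step 10 | 1-{3-[(2R)-2-(TBS-oxy)-3-methylbut-3-en-1-yl]-2-hydroxy-6-methoxy-5-(3-methylbut-2-en-1-yl)-4-(TIPS-oxy)phenyl}-5-methylhex-4-en-1-ol (both carbinol epimers) | C=C(C)[C@H](O[Si](C)(C)C(C)(C)C)Cc1c(O[Si](C(C)C)(C(C)C)C(C)C)c(CC=C(C)C)c(OC)c(C(O)CCC=C(C)C)c1O
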